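## Structural features

The target is a C30 bicyclic triterpenoid: a trans-fused decalin (ring A = C1–C5 and C10, ring B = C5–C10) carrying on C9 a sixteen-carbon chain (C11–C22 with its methyl branches). The chain has two E-trisubstituted alkenes (C13=C14, C17=C18) and a terminal isopropylidene group (C21=C22). The five stereocentres are 3S (equatorial β-hydroxyl beside the C4 gem-dimethyl group), 5R (α-H), 10S (β-methyl), 9R (β chain) and 8R (α-hydroxyl, β-methyl). C8, C9 and C10 stand in a row, C8 and C10 are fully substituted, and their methyl groups are syn-diaxial. The tertiary C8 carbinol dehydrates easily under acid, and the 1,5-polyene chain cyclises or isomerises with acid and forbids hydrogenation once attached, so the chain is joined late and the late steps are basic, neutral or fluoride-based. The real difficulty is the C8–C9–C10 triad with its congested C9–C10 bond, next to the trans ring fusion. The plan uses the oxygen pattern of ring A: O–C3 is para to quaternary C10 and ortho to methyl-bearing C4, so ring A is the reduced form of a 2,4-dimethylphenol with the ring B tether on C5, between the two methyl groups. The para carbon C10 of that phenoxide can attack an allyl cation spanning C9–C11–C12. This closes ring B, makes C10 quaternary so the dienone cannot re-aromatise, and leaves C11=C12 as the handle for the chain.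

## Logic of the disconnections

**30 ⇒ 29 ⇒ 21 + 27.** 30 is traced to its C8 silyl ether 29, which is cut at C12–C13. That bond joins an sp3 carbon reachable by hydroboration of a vinyl group to the sp2 carbon of a geometrically defined alkenyl iodide, so the acid-sensitive polyene arrives whole, late, and with its E geometry already fixed. The gain is a C14 chain piece 27 and a core 21 that holds all five stereocentres. The forward step needs terminal hydroboration of a vinyl group flanked by two quaternary carbons and coupling with retention of geometry beside a free C3 hydroxyl.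

**21 ⇒ 20 ⇒ 19 ⇒ 18 ⇒ 17.** The C3–H bond of 21 is cut back to ketone 20; the forward hydride must arrive axially from the α face. In 20 the second C4–CH3 bond and the C5–H bond are cut together, through enolate 19, to enone 18. This needs protonation of C5 trans to the C10 methyl and C-methylation of a regiodefined enolate. 18 is traced to 17 by restoring C1=C2, which needs hydride delivery to C1 and not to C5 or the carbonyl. The gain is a ring A that is a dearomatised phenol.

**17 ⇒ 16.** The C9–C10 bond is cut; it is the only ring B bond whose cleavage turns ring A back into an aromatic ring. Two rings and three stereocentres become one benzene ring and a chain with one stereocentre (C8). The forward step needs C-alkylation of a phenoxide at the para carbon and not the ortho carbon, at the internal allyl terminus, with control of C9 and C10 relative to C8.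

**16 ⇒ 15 ⇒ 14 ⇒ 12 + 13.** The phenol of 16 is carried as its bulky silyl ether 15 until the step before the cyclisation, so that no free phenol meets the hydride, titanium, phosphine/iodine and ruthenium steps. The C8 silyl ether is removed to give 14, and C11=C12 is cut by metathesis into 12 and 13. Metathesis comes before silylation of the carbinol because a silylated tertiary allylic ether hardly enters the metathesis cycle, whereas the free carbinol does. The forward steps need E-selective cross-metathesis and selective cleavage of an aryl silyl ether beside a tertiary alkyl silyl ether and a carbonate.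

**12 ⇒ 11 ⇒ 10 ⇒ 9.** The C8 stereocentre is traced through the epoxy iodide 11 to the epoxy alcohol 10 and the E allylic alcohol 9. The C8–O bond made in the epoxidation is never broken afterwards, so a catalyst-controlled epoxidation fixes 8R. The forward steps need the correct tartrate antipode and a reductive opening that leaves the quaternary C–O bond alone.

**9 ⇒ 8 ⇒ 7.** The C8=C9 double bond of the allylic alcohol is cut by a two-carbon carbonyl olefination, leaving methyl ketone 7. The forward step needs E selectivity at a methyl ketone; the minor isomer is removed.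

**7 ⇒ 5 + 6.** The aryl–C6 bond is cut. An aryl bromide and an allylic alcohol give the saturated ketone in one operation. The forward step needs insertion at a bromide flanked by two methyl groups.

**5 ⇒ 4 ⇒ 3 ⇒ 2 ⇒ 1.** The C3–O bond is traced through ester 3 to the aryl ketone 2, and the C–C bond of that ketone to 1. Electrophilic acylation of 1 has a single activated position, and oxygen insertion then turns it into the phenol oxygen. The forward steps need aryl migration and a silyl group that lasts to step 12.

**27 ⇒ 26 ⇒ 25 ⇒ 24 ⇒ 22 + 23.** The C–I and C–CH3 bonds across C13=C14 are cut together (methyl–metal addition to a terminal alkyne, 26), and the C15–C16 bond is cut between a propargyl anion 22 and an allylic bromide 23. The E geometry of C13=C14 comes from syn addition, and that of C17=C18 is bought with 23.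

## Other disconnections considered

**Alternative 1:** cut C5–C10 and C8–C9 together (intramolecular Diels–Alder). Heating triene A1 would add the (E)-enoate C9=C10 across the (E,E)-1-silyloxydiene C5=C6–C7=C8 and give decalin A2.
- In favour: two rings, two bonds and four stereocentres (C5, C8, C9, C10) form in one thermal step from an open chain. The reaction class is well precedented for deca-1,7,9-trienes, and suprafacial addition ties C8, C9 and C10 together. On precedent and on bonds made per step it is the better of the two plans.
- Against: the dienophile is β,β-disubstituted and the diene terminus C5 sits next to the quaternary C4, so the cycloaddition should be slow. Facial and endo/exo control rest only on the remote C3 acetate. C8 in A2 is a secondary silyl ether without its methyl group. Oxidation and methyl addition would be expected to bring the methyl from the α face, away from the axial C10 methyl, giving the wrong 8β-carbinol, so a methylenation, α-epoxidation and hydride sequence would be needed. C6=C7 must be reduced and the C9 ester homologated by two carbons.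
- Comparison: the chosen plan places the C8 methyl and oxygen before ring closure and leaves a vinyl group of the right length. It is shorter after the key step but rests on an untested cyclisation.

**Alternative 2:** cut C5–C6 and C9–C10 (conjugate addition, then enolate alkylation). A butenyl cuprate would add to C5 of enone A3 and the enolate would be alkylated at C10 by a bromoacetate ester, giving A4.
- In favour: this is a textbook reaction type, the trans relation of C5 and C10 follows from the ring, and the precursor is small. On reliability of the key step it is better than the chosen plan.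
- Against: no ring is closed. The β-carbon C5 is neopentyl and the enolate alkylation creates a quaternary centre beside it, so both halves are hindered. A4 carries a surplus C1 ketone and the wrong C3 configuration. Ring B, C8 and C9 are all still to be made.
- Comparison: mechanistically safer, but structurally it solves only C5 and C10 and is clearly longer.

**Alternative 3:** cut C8–C9 (ketyl–olefin cyclisation). SmI2 (divalent samarium) would reduce the C8 methyl ketone of A5 to a ketyl that adds to C9 of the (E)-enoate, giving A6.
- In favour: it is mild and chemoselective, the reaction class is known, and the free tertiary C8 carbinol appears directly. Ring A is already saturated, so nothing corresponds to steps 14–16 of the chosen route. On these points it is the equal or the better.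
- Against: the ketyl must attack a β-carbon attached to quaternary C10 in a 6-exo closure, which is slower and less stereoregular than 5-exo closure. The trans relation of the C8 hydroxyl and the C9 chain, with the methyl axial, is not assured. A5 already needs ring A with C3, C5 and quaternary C10 set, so the hard part is moved, not removed. The ester needs reduction, activation and coupling (three steps) where the vinyl group of the chosen plan needs one.
- Comparison: equal in closing ring B last, better in precedent, weaker in overall step count and in the access to its precursor.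

Key step: step 13

Remark: the (R,R) antipode of the ligand in step 13 is taken as the one matched with the 8R centre; if the sense of induction is the reverse, the (S,S) antipode is used and nothing else changes.

Remark: the descriptors were checked atom by atom. 4R in 16 is the same spatial arrangement as 8R in 30, and 4aR,5R,6R in 17 correspond to C10, C9 and C8 of 30 (the letter at C10 becomes S in 20–30 only because CIP priorities change).

## Route

Step 1
Reactants: 1 2-bromo-1,3-dimethylbenzene
Product: 2 1-(3-bromo-2,4-dimethylphenyl)ethan-1-one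
Conditions: AcCl, AlCl3, CH2Cl2, 0 °C → rt
Reagents that add atoms: acetyl chloride CC(Cl)=O
Why: Friedel–Crafts acylation; the position ortho to one methyl, para to the other and meta to bromine is the only doubly activated one, so a single ketone is expected.

Step 2
Reactants: 2 1-(3-bromo-2,4-dimethylphenyl)ethan-1-one
Product: 4 3-bromo-2,4-dimethylphenol, via aryl acetate 3 (not isolated)
Conditions: mCPBA, TFA (cat.), CH2Cl2, rt; then K2CO3, MeOH, rt
Reagents that add atoms: 3-chloroperbenzoic acid OOC(=O)c1cccc(Cl)c1
Why: Baeyer–Villiger oxidation in which the electron-rich ortho-substituted aryl group migrates in preference to methyl, followed by methanolysis of the aryl acetate; the oxygen of the future C3 is installed.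

Step 3
Reactants: 4 3-bromo-2,4-dimethylphenol
Product: 5 (3-bromo-2,4-dimethylphenoxy)tri(propan-2-yl)silane
Conditions: i-Pr3SiCl, imidazole, DMF, rt
Reagents that add atoms: chlorotri(propan-2-yl)silane CC(C)[Si](Cl)(C(C)C)C(C)C
Why: Silylation of a phenol; the bulky aryl silyl ether survives the base, hydride, titanium, zinc, ruthenium and silyl triflate steps 4–11 and is later cleaved by fluoride faster than any alkyl silyl ether.

Step 4
Reactants: 5 (3-bromo-2,4-dimethylphenoxy)tri(propan-2-yl)silane; 6 but-3-en-2-ol (racemic)
Product: 7 4-[2,6-dimethyl-3-(triisopropylsilyloxy)phenyl]butan-2-one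
Conditions: Pd(OAc)2 (5 mol%), P(t-Bu)3·HBF4 (10 mol%), Cy2NMe, dioxane, 100 °C
Reagents that add atoms: none
Why: Heck arylation of an allylic alcohol: insertion at the terminal carbon, β-hydride elimination toward the carbinol carbon and tautomerisation give the saturated methyl ketone directly. The electron-rich bulky phosphine is chosen because the bromide is flanked by two methyl groups; the stereocentre of 6 is destroyed, so the racemate is used.

Step 5
Reactants: 7 4-[2,6-dimethyl-3-(triisopropylsilyloxy)phenyl]butan-2-one
Product: 8 ethyl (2E)-5-[2,6-dimethyl-3-(triisopropylsilyloxy)phenyl]-3-methylpent-2-enoate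
Conditions: (EtO)2P(O)CH2CO2Et, NaH, THF, 0 °C → reflux; chromatographic removal of the Z isomer
Reagents that add atoms: triethyl phosphonoacetate CCOC(=O)CP(=O)(OCC)OCC
Why: Horner–Wadsworth–Emmons olefination; methyl ketones give mainly the E enoate (ester trans to the larger chain), and the minor Z isomer is separated here or at 9.

Step 6
Reactants: 8 ethyl (2E)-5-[2,6-dimethyl-3-(triisopropylsilyloxy)phenyl]-3-methylpent-2-enoate
Product: 9 (2E)-5-[2,6-dimethyl-3-(triisopropylsilyloxy)phenyl]-3-methylpent-2-en-1-ol
Conditions: i-Bu2AlH (2.5 equiv), CH2Cl2, −78 °C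
Reagents that add atoms: none
Why: 1,2-Reduction of a conjugated ester to the allylic alcohol by an aluminium hydride; alkene geometry and aryl silyl ether are untouched.

Step 7
Reactants: 9 (2E)-5-[2,6-dimethyl-3-(triisopropylsilyloxy)phenyl]-3-methylpent-2-en-1-ol
Product: 10 [(2R,3R)-3-{2-[2,6-dimethyl-3-(triisopropylsilyloxy)phenyl]ethyl}-3-methyloxiran-2-yl]methanol
Conditions: Ti(Oi-Pr)4 (10 mol%), D-(−)-diethyl tartrate (12 mol%), t-BuOOH, 4 Å MS, CH2Cl2, −20 °C
Reagents that add atoms: tert-butyl hydroperoxide CC(C)(C)OO
Why: Sharpless asymmetric epoxidation of an (E)-3,3-disubstituted allylic alcohol (geraniol type); the D-(−)-tartrate catalyst delivers oxygen to the face that gives the (2R,3R) epoxide, which fixes the future C8 as R.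

Step 8
Reactants: 10 [(2R,3R)-3-{2-[2,6-dimethyl-3-(triisopropylsilyloxy)phenyl]ethyl}-3-methyloxiran-2-yl]methanol
Product: 11 (2S,3R)-3-{2-[2,6-dimethyl-3-(triisopropylsilyloxy)phenyl]ethyl}-2-(iodomethyl)-3-methyloxirane
Conditions: PPh3, I2, imidazole, THF, 0 °C
Reagents that add atoms: iodine II
Why: Appel-type iodination of the primary alcohol under neutral conditions that leave the trisubstituted epoxide closed; the descriptor at C2 changes only through CIP priorities.

Step 9
Reactants: 11 (2S,3R)-3-{2-[2,6-dimethyl-3-(triisopropylsilyloxy)phenyl]ethyl}-2-(iodomethyl)-3-methyloxirane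
Product: 12 (3R)-5-[2,6-dimethyl-3-(triisopropylsilyloxy)phenyl]-3-methylpent-1-en-3-ol
Conditions: Zn dust, AcOH (2 equiv), MeOH, rt → 40 °C
Reagents that add atoms: none
Why: Reductive elimination of a 2,3-epoxy iodide: zinc inserts into the C–I bond and the adjacent epoxide C–O bond is expelled, giving the transposed tertiary allylic alcohol. The C–O bond at the quaternary carbon is not broken, so its configuration (3R, the future 8R) is retained.

Step 10
Reactants: 12 (3R)-5-[2,6-dimethyl-3-(triisopropylsilyloxy)phenyl]-3-methylpent-1-en-3-ol; 13 methyl prop-2-en-1-yl carbonate (5 equiv)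
Product: 14 methyl (2E,4R)-6-[2,6-dimethyl-3-(triisopropylsilyloxy)phenyl]-4-hydroxy-4-methylhex-2-en-1-yl carbonate
Conditions: Hoveyda–Grubbs second-generation catalyst (5 mol%), CH2Cl2, 40 °C
Reagents that add atoms: none
Why: Olefin cross-metathesis between a hindered, slowly homodimerising vinyl carbinol and an excess of a fast-reacting allyl partner; the quaternary allylic carbon enforces the E alkene. It is run on the free carbinol because its silyl ether would be nearly inert to the ruthenium carbene.

Step 11
Reactants: 14 methyl (2E,4R)-6-[2,6-dimethyl-3-(triisopropylsilyloxy)phenyl]-4-hydroxy-4-methylhex-2-en-1-yl carbonate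
Product: 15 methyl (2E,4R)-6-[2,6-dimethyl-3-(triisopropylsilyloxy)phenyl]-4-methyl-4-(triethylsilyloxy)hex-2-en-1-yl carbonate
Conditions: Et3SiOTf, 2,6-lutidine, CH2Cl2, −78 → 0 °C
Reagents that add atoms: triethylsilyl trifluoromethanesulfonate CC[Si](CC)(CC)OS(=O)(=O)C(F)(F)F
Why: Silylation of a tertiary alcohol with a silyl triflate and a hindered base; the ether keeps the C8 oxygen from acting as a nucleophile or proton source in steps 13–15 and is small enough to be removed at the end.

Step 12
Reactants: 15 methyl (2E,4R)-6-[2,6-dimethyl-3-(triisopropylsilyloxy)phenyl]-4-methyl-4-(triethylsilyloxy)hex-2-en-1-yl carbonate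
Product: 16 methyl (2E,4R)-6-(3-hydroxy-2,6-dimethylphenyl)-4-methyl-4-(triethylsilyloxy)hex-2-en-1-yl carbonate
Conditions: TBAF (1.1 equiv), AcOH (1.1 equiv), THF, 0 °C
Reagents that add atoms: none
Why: Fluoride cleavage of an aryl silyl ether, which is much faster (phenoxide leaving group) than cleavage of the hindered tertiary alkyl silyl ether; the acetic acid buffer keeps the phenol protonated so that the carbonate is not attacked.

Step 13
Reactants: 16 methyl (2E,4R)-6-(3-hydroxy-2,6-dimethylphenyl)-4-methyl-4-(triethylsilyloxy)hex-2-en-1-yl carbonate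
Product: 17 (4aR,5R,6R)-5-ethenyl-1,4a,6-trimethyl-6-(triethylsilyloxy)-5,6,7,8-tetrahydronaphthalen-2(4aH)-one
Conditions: Pd2(dba)3·CHCl3 (2.5 mol%), (R,R)-DACH-phenyl Trost ligand (7.5 mol%), degassed CH2Cl2 (0.01 M), rt
Reagents that add atoms: none
Why: Proposed new method: zerovalent palladium ionises the allylic carbonate of 16 anti to the leaving group to a cationic syn π-allyl complex spanning C9–C11–C12, the methyl carbonate anion loses CO2 and the methoxide deprotonates the phenol, and the para carbon C10 of the phenoxide then attacks C9 on the face opposite to palladium; the closest known reaction types are palladium- and iridium-catalysed intramolecular allylic dearomatisations of para-tethered phenols to spirocyclohexadienones, the cyclisation of phenol allyl carbonates to 2-vinylchromans with this ligand class, and base-mediated para-alkylation of phenoxides to fused dienones. Ring B closes in a 6-exo mode at the internal allyl terminus with C11=C12 left outside the ring; closure at C12 would need an eight-membered ring and O-alkylation a meta-bridged ring, so neither competes within the molecule. C9 is set by the allyl face that carries palladium: the two diastereomeric complexes interconvert through the η1 form at C12, and the chiral ligand, matched with the 8R centre, should let the complex that leads to 9R react faster. C10 is set by the chair-like transition state in which the C8 silyloxy group and the vinyl group are equatorial, which places the C10 methyl axial and syn to the C8 methyl. The selectivity needed is para (C10) over ortho (C4) C-alkylation; it is secured by the larger para coefficient of the phenoxide HOMO, by the crowding of C4 between C3–O and C5, and by the greater stability of the cross-conjugated dienone. C10 becomes quaternary, so 17 cannot return to a phenol, and high dilution suppresses intermolecular O-allylation, which is in any case reversible under the catalyst.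

Step 14
Reactants: 17 (4aR,5R,6R)-5-ethenyl-1,4a,6-trimethyl-6-(triethylsilyloxy)-5,6,7,8-tetrahydronaphthalen-2(4aH)-one
Product: 18 (4aR,5R,6R)-5-ethenyl-1,4a,6-trimethyl-6-(triethylsilyloxy)-4,4a,5,6,7,8-hexahydronaphthalen-2(3H)-one
Conditions: K(s-Bu)3BH (1.05 equiv), THF, −78 °C; then sat. aq NH4Cl
Reagents that add atoms: none
Why: Conjugate (1,4) reduction by a hindered trialkylborohydride: hydride goes to C1, the unsubstituted β-carbon of the disubstituted enone, not to the fully substituted C5 or the flanked carbonyl, and protonation at C2 on work-up leaves the C4=C5 enone. The isolated vinyl group and the silyl ether are inert.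

Step 15
Reactants: 18 (4aR,5R,6R)-5-ethenyl-1,4a,6-trimethyl-6-(triethylsilyloxy)-4,4a,5,6,7,8-hexahydronaphthalen-2(3H)-one
Product: 20 (4aS,5R,6R,8aR)-5-ethenyl-1,1,4a,6-tetramethyl-6-(triethylsilyloxy)octahydronaphthalen-2(1H)-one, via lithium enolate 19 (not isolated)
Conditions: Li (2.5 equiv), t-BuOH (1.0 equiv), NH3(l)/THF, −78 °C; isoprene; then CH3I (5 equiv), −78 → −33 °C
Reagents that add atoms: iodomethane CI
Why: Dissolving-metal reductive alkylation of an enone: two-electron reduction with one equivalent of proton donor puts hydrogen on C5 axially, trans to the C10 methyl (trans-decalin, 5α-H), and leaves the C3–C4 lithium enolate regiospecifically; methylation at C4 completes the gem-dimethyl group. Excess lithium is destroyed with isoprene before the iodide is added, and the terminal alkene is not reduced without excess proton donor.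

Step 16
Reactants: 20 (4aS,5R,6R,8aR)-5-ethenyl-1,1,4a,6-tetramethyl-6-(triethylsilyloxy)octahydronaphthalen-2(1H)-one
Product: 21 (2S,4aS,5R,6R,8aR)-5-ethenyl-1,1,4a,6-tetramethyl-6-(triethylsilyloxy)decahydronaphthalen-2-ol
Conditions: NaBH4, MeOH/THF, 0 °C
Reagents that add atoms: none
Why: Borohydride reduction of a cyclohexanone flanked by a gem-dimethyl group: hydride adds axially from the α face, away from the axial 4β- and 10β-methyl groups, giving the equatorial 3β (3S) alcohol.

Step 17
Reactants: 22 trimethyl(prop-1-yn-1-yl)silane; 23 (2E)-1-bromo-3,7-dimethylocta-2,6-diene (geranyl bromide)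
Product: 25 (5E)-6,10-dimethylundeca-5,9-dien-1-yne, via silylated enyne 24 (not isolated)
Conditions: 22, n-BuLi, THF, −78 → −20 °C; 23, −78 → 0 °C; then K2CO3, MeOH, rt
Reagents that add atoms: none
Why: Alkylation of a propargyllithium at the primary carbon of an allylic bromide; the silyl group blocks the alkyne terminus and disfavours the allenyl product, and the E alkene of 23 is untouched. In-flask protodesilylation by carbonate in methanol frees the terminal alkyne.

Step 18
Reactants: 25 (5E)-6,10-dimethylundeca-5,9-dien-1-yne
Product: 27 (1E,5E)-1-iodo-2,6,10-trimethylundeca-1,5,9-triene, via alkenylalane 26 (not isolated)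
Conditions: AlMe3 (2 equiv), Cp2ZrCl2 (25 mol%), CH2Cl2, 0 °C → rt; then I2, THF, −30 → 0 °C
Reagents that add atoms: trimethylaluminium C[Al](C)C; iodine II
Why: Negishi zirconium-catalysed carboalumination: syn addition of methyl and aluminium across the terminal alkyne with aluminium on the terminal carbon, then iodinolysis with retention, gives the (E)-alkenyl iodide.

Step 19
Reactants: 21 (2S,4aS,5R,6R,8aR)-5-ethenyl-1,1,4a,6-tetramethyl-6-(triethylsilyloxy)decahydronaphthalen-2-ol; 27 (1E,5E)-1-iodo-2,6,10-trimethylundeca-1,5,9-triene
Product: 29 (2S,4aS,5R,6R,8aR)-1,1,4a,6-tetramethyl-6-(triethylsilyloxy)-5-[(3E,7E)-4,8,12-trimethyltrideca-3,7,11-trien-1-yl]decahydronaphthalen-2-ol, via alkylborane 28 (not isolated)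
Conditions: 9-BBN dimer (1.5 equiv), THF, 0 → 50 °C; then 27, Pd(dppf)Cl2 (5 mol%), AsPh3 (10 mol%), Cs2CO3, DMF/H2O, rt
Reagents that add atoms: none
Why: Hydroboration with 9-BBN places boron on the terminal carbon C12 (one extra equivalent is consumed by the C3 hydroxyl); B-alkyl Suzuki–Miyaura coupling with the alkenyl iodide proceeds with retention of the E geometry. The aqueous base quenches residual B–H before 27 is added, so its trisubstituted alkenes are not hydroborated.

Step 20
Reactants: 29 (2S,4aS,5R,6R,8aR)-1,1,4a,6-tetramethyl-6-(triethylsilyloxy)-5-[(3E,7E)-4,8,12-trimethyltrideca-3,7,11-trien-1-yl]decahydronaphthalen-2-ol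
Product: 30 (2S,4aS,5R,6R,8aR)-1,1,4a,6-tetramethyl-5-[(3E,7E)-4,8,12-trimethyltrideca-3,7,11-trien-1-yl]decahydronaphthalene-2,6-diol
Conditions: TBAF, THF, 50 °C
Reagents that add atoms: none
Why: Fluoride cleavage of the hindered tertiary triethylsilyl ether; the basic medium spares the tertiary carbinol and the polyene, which acid would not.

## Compound list

1 | 2-bromo-1,3-dimethylbenzene | Cc1cccc(C)c1Br | starting material
2 | 1-(3-bromo-2,4-dimethylphenyl)ethan-1-one | CC(=O)c1ccc(C)c(Br)c1C | intermediate
3 | 3-bromo-2,4-dimethylphenyl acetate | CC(=O)Oc1ccc(C)c(Br)c1C | intermediate (not isolated)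
4 | 3-bromo-2,4-dimethylphenol | Cc1ccc(O)c(C)c1Br | intermediate
5 | (3-bromo-2,4-dimethylphenoxy)tri(propan-2-yl)silane | Cc1ccc(O[Si](C(C)C)(C(C)C)C(C)C)c(C)c1Br | intermediate
6 | but-3-en-2-ol (racemic) | CC(O)C=C | starting material
7 | 4-[2,6-dimethyl-3-(triisopropylsilyloxy)phenyl]butan-2-one | CC(=O)CCc1c(C)ccc(O[Si](C(C)C)(C(C)C)C(C)C)c1C | intermediate
8 | ethyl (2E)-5-[2,6-dimethyl-3-(triisopropylsilyloxy)phenyl]-3-methylpent-2-enoate | CCOC(=O)/C=C(\C)CCc1c(C)ccc(O[Si](C(C)C)(C(C)C)C(C)C)c1C | intermediate
9 | (2E)-5-[2,6-dimethyl-3-(triisopropylsilyloxy)phenyl]-3-methylpent-2-en-1-ol | OC/C=C(\C)CCc1c(C)ccc(O[Si](C(C)C)(C(C)C)C(C)C)c1C | intermediate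
10 | [(2R,3R)-3-{2-[2,6-dimethyl-3-(triisopropylsilyloxy)phenyl]ethyl}-3-methyloxiran-2-yl]methanol | Cc1ccc(O[Si](C(C)C)(C(C)C)C(C)C)c(C)c1CC[C@@]2(C)O[C@@H]2CO | intermediate
11 | (2S,3R)-3-{2-[2,6-dimethyl-3-(triisopropylsilyloxy)phenyl]ethyl}-2-(iodomethyl)-3-methyloxirane | Cc1ccc(O[Si](C(C)C)(C(C)C)C(C)C)c(C)c1CC[C@@]2(C)O[C@@H]2CI | intermediate
12 | (3R)-5-[2,6-dimethyl-3-(triisopropylsilyloxy)phenyl]-3-methylpent-1-en-3-ol | Cc1ccc(O[Si](C(C)C)(C(C)C)C(C)C)c(C)c1CC[C@@](C)(O)C=C | intermediate
13 | methyl prop-2-en-1-yl carbonate (allyl methyl carbonate) | C=CCOC(=O)OC | starting material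
14 | methyl (2E,4R)-6-[2,6-dimethyl-3-(triisopropylsilyloxy)phenyl]-4-hydroxy-4-methylhex-2-en-1-yl carbonate | Cc1ccc(O[Si](C(C)C)(C(C)C)C(C)C)c(C)c1CC[C@@](C)(O)/C=C/COC(=O)OC | intermediate
15 | methyl (2E,4R)-6-[2,6-dimethyl-3-(triisopropylsilyloxy)phenyl]-4-methyl-4-(triethylsilyloxy)hex-2-en-1-yl carbonate | Cc1ccc(O[Si](C(C)C)(C(C)C)C(C)C)c(C)c1CC[C@@](C)(O[Si](CC)(CC)CC)/C=C/COC(=O)OC | intermediate
16 | methyl (2E,4R)-6-(3-hydroxy-2,6-dimethylphenyl)-4-methyl-4-(triethylsilyloxy)hex-2-en-1-yl carbonate | Cc1ccc(O)c(C)c1CC[C@@](C)(O[Si](CC)(CC)CC)/C=C/COC(=O)OC | intermediate (precursor of the key step)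
17 | (4aR,5R,6R)-5-ethenyl-1,4a,6-trimethyl-6-(triethylsilyloxy)-5,6,7,8-tetrahydronaphthalen-2(4aH)-one (8α-silyloxy-8β,10β-dimethyl-9β-vinyl 1,4-dien-3-one) | C=C[C@@H]1[C@@]2(C)C=CC(=O)C(C)=C2CC[C@@]1(C)O[Si](CC)(CC)CC | intermediate (product of the key step)
18 | (4aR,5R,6R)-5-ethenyl-1,4a,6-trimethyl-6-(triethylsilyloxy)-4,4a,5,6,7,8-hexahydronaphthalen-2(3H)-one | C=C[C@@H]1[C@@]2(C)CCC(=O)C(C)=C2CC[C@@]1(C)O[Si](CC)(CC)CC | intermediate
19 | lithium C3–C4 enolate of the 5α-H 4-methyl 3-ketone (20 without its second C4 methyl) | C=C[C@@H]1[C@@]2(C)CCC([O-])=C(C)[C@@H]2CC[C@@]1(C)O[Si](CC)(CC)CC.[Li+] | intermediate (not isolated)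
20 | (4aS,5R,6R,8aR)-5-ethenyl-1,1,4a,6-tetramethyl-6-(triethylsilyloxy)octahydronaphthalen-2(1H)-one | C=C[C@@H]1[C@@]2(C)CCC(=O)C(C)(C)[C@@H]2CC[C@@]1(C)O[Si](CC)(CC)CC | intermediate
21 | (2S,4aS,5R,6R,8aR)-5-ethenyl-1,1,4a,6-tetramethyl-6-(triethylsilyloxy)decahydronaphthalen-2-ol | C=C[C@@H]1[C@@]2(C)CC[C@H](O)C(C)(C)[C@@H]2CC[C@@]1(C)O[Si](CC)(CC)CC | intermediate
22 | trimethyl(prop-1-yn-1-yl)silane | CC#C[Si](C)(C)C | starting material
23 | (2E)-1-bromo-3,7-dimethylocta-2,6-diene (geranyl bromide) | CC(C)=CCC/C(C)=C/CBr | starting material
24 | [(5E)-6,10-dimethylundeca-5,9-dien-1-yn-1-yl]trimethylsilane | C[Si](C)(C)C#CCC/C=C(\C)CCC=C(C)C | intermediate (not isolated)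
25 | (5E)-6,10-dimethylundeca-5,9-dien-1-yne | C#CCC/C=C(\C)CCC=C(C)C | intermediate
26 | dimethyl[(1E,5E)-2,6,10-trimethylundeca-1,5,9-trien-1-yl]alumane | C[Al](C)/C=C(\C)CC/C=C(\C)CCC=C(C)C | intermediate (not isolated)
27 | (1E,5E)-1-iodo-2,6,10-trimethylundeca-1,5,9-triene | I/C=C(\C)CC/C=C(\C)CCC=C(C)C | intermediate
28 | 9-alkyl-9-borabicyclo[3.3.1]nonane from 21 (vinyl group converted into CH2CH2–B) | B1(CC[C@@H]3[C@@]4(C)CC[C@H](O)C(C)(C)[C@@H]4CC[C@@]3(C)O[Si](CC)(CC)CC)C2CCCC1CCC2 | intermediate (not isolated)
29 | (2S,4aS,5R,6R,8aR)-1,1,4a,6-tetramethyl-6-(triethylsilyloxy)-5-[(3E,7E)-4,8,12-trimethyltrideca-3,7,11-trien-1-yl]decahydronaphthalen-2-ol | CC(C)=CCC/C(C)=C/CC/C(C)=C/CC[C@@H]1[C@@]2(C)CC[C@H](O)C(C)(C)[C@@H]2CC[C@@]1(C)O[Si](CC)(CC)CC | intermediate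
30 | (2S,4aS,5R,6R,8aR)-1,1,4a,6-tetramethyl-5-[(3E,7E)-4,8,12-trimethyltrideca-3,7,11-trien-1-yl]decahydronaphthalene-2,6-diol (3S,5R,8R,9R,10S in labdane numbering) | CC(C)=CCC/C(C)=C/CC/C(C)=C/CC[C@@H]1[C@@]2(C)CC[C@H](O)C(C)(C)[C@@H]2CC[C@@]1(C)O | target

## Step count and weak points

Total: 20 steps. Longest linear sequence: 18 steps (steps 1–16, 19, 20); the alkenyl iodide 27 takes 2 steps (17, 18).

**Step 13 (key step).** Three processes may spoil it.
- C-alkylation may occur at the ortho carbon C4, which is also six atoms from C9, or intermolecular O-allylation may lead to oligomers.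
- Facial selectivity may be poor. The chair with the C8 silyloxy group axial avoids the methyl/methyl syn-diaxial contact and leads to the 9,10-bis-epimer, so the ligand must overrule the substrate.
- Bond formation between the neopentyl allyl terminus and a substituted arene carbon may be slow enough for the catalyst to decay.

The other ligand antipode and an achiral bisphosphine would be tried to read the intrinsic bias.

**Step 4.** Oxidative addition and insertion at a bromide between two methyl groups may be slow, so protodebromination or β-hydride elimination toward the benzylic side (an allylic alcohol instead of the ketone) may take over. The fallback sets out from 5. Bromine–lithium exchange (n-BuLi, THF, −78 °C) and DMF give 2,6-dimethyl-3-(triisopropylsilyloxy)benzaldehyde F1. Wittig reaction with Ph3P=CHC(O)CH3 in hot toluene gives (3E)-4-[2,6-dimethyl-3-(triisopropylsilyloxy)phenyl]but-3-en-2-one F2. Hydrogenation over palladium on carbon (Pd/C, EtOAc) saturates the enone and rejoins the route at 7.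

**Step 10.** The hindered vinyl carbinol may enter the catalytic cycle too slowly, so the carbonate partner only homodimerises and the catalyst decays. The fallback sets out from 12 and builds the same alkene by carbonyl chemistry. Cleavage of the vinyl group (OsO4 cat., NaIO4, 2,6-lutidine, dioxane/H2O) gives (2R)-4-[2,6-dimethyl-3-(triisopropylsilyloxy)phenyl]-2-hydroxy-2-methylbutanal F3. The stabilised ylide Ph3P=CHCO2Et gives ethyl (2E,4R)-6-[2,6-dimethyl-3-(triisopropylsilyloxy)phenyl]-4-hydroxy-4-methylhex-2-enoate F4. Reduction with i-Bu2AlH gives (2E,4R)-6-[2,6-dimethyl-3-(triisopropylsilyloxy)phenyl]-4-methylhex-2-ene-1,4-diol F5. Methyl chloroformate and pyridine at 0 °C acylate only the primary allylic hydroxyl and rejoin the route at 14.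

**Step 14.** Hydride may attack the carbonyl (the dienol would then aromatise with methyl migration), or over-reduction may follow if the enolate is protonated in the flask. The fallback sets out from 17 and replaces the borohydride by copper hydride catalysis, which distinguishes the two enone units by substitution. Cu(OAc)2 (cat.), 1,2-bis(diphenylphosphino)benzene and PhMe2SiH in toluene should give the silyl dienol ether [(4aR,5R,6R)-5-ethenyl-1,4a,6-trimethyl-6-(triethylsilyloxy)-4,4a,5,6,7,8-hexahydronaphthalen-2-yl]oxy(dimethyl)phenylsilane F6. Methanolysis with K2CO3 then rejoins the route at 18.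

**Step 15.** The enolate may be quenched by proton transfer in ammonia before it is methylated (giving the 4-monomethyl ketone), or alkylation at the tetrasubstituted enolate carbon may be incomplete. The fallback sets out from 18 and separates reduction from alkylation. After Li/NH3/t-BuOH the ammonia is evaporated and the enolate is trapped with Me3SiCl/Et3N as the silyl enol ether (4aS,5R,6R,8aR)-5-ethenyl-1,4a,6-trimethyl-6-(triethylsilyloxy)-2-(trimethylsilyloxy)-3,4,4a,5,6,7,8,8a-octahydronaphthalene F7, which is isolated. Methyllithium in THF regenerates the lithium enolate free of ammonia, and iodomethane with DMPU methylates C4, rejoining the route at 20.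

## Further compounds

F1 | step 4 | 2,6-dimethyl-3-(triisopropylsilyloxy)benzaldehyde | Cc1ccc(O[Si](C(C)C)(C(C)C)C(C)C)c(C)c1C=O
F2 | step 4 | (3E)-4-[2,6-dimethyl-3-(triisopropylsilyloxy)phenyl]but-3-en-2-one | CC(=O)/C=C/c1c(C)ccc(O[Si](C(C)C)(C(C)C)C(C)C)c1C
F3 | step 10 | (2R)-4-[2,6-dimethyl-3-(triisopropylsilyloxy)phenyl]-2-hydroxy-2-methylbutanal | Cc1ccc(O[Si](C(C)C)(C(C)C)C(C)C)c(C)c1CC[C@@](C)(O)C=O
F4 | step 10 | ethyl (2E,4R)-6-[2,6-dimethyl-3-(triisopropylsilyloxy)phenyl]-4-hydroxy-4-methylhex-2-enoate | Cc1ccc(O[Si](C(C)C)(C(C)C)C(C)C)c(C)c1CC[C@@](C)(O)/C=C/C(=O)OCC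
F5 | step 10 | (2E,4R)-6-[2,6-dimethyl-3-(triisopropylsilyloxy)phenyl]-4-methylhex-2-ene-1,4-diol | Cc1ccc(O[Si](C(C)C)(C(C)C)C(C)C)c(C)c1CC[C@@](C)(O)/C=C/CO
F6 | step 14 | [(4aR,5R,6R)-5-ethenyl-1,4a,6-trimethyl-6-(triethylsilyloxy)-4,4a,5,6,7,8-hexahydronaphthalen-2-yl]oxy(dimethyl)phenylsilane | C=C[C@@H]1[C@@]2(C)CC=C(O[Si](C)(C)c3ccccc3)C(C)=C2CC[C@@]1(C)O[Si](CC)(CC)CC
F7 | step 15 | (4aS,5R,6R,8aR)-5-ethenyl-1,4a,6-trimethyl-6-(triethylsilyloxy)-2-(trimethylsilyloxy)-3,4,4a,5,6,7,8,8a-octahydronaphthalene | C=C[C@@H]1[C@@]2(C)CCC(O[Si](C)(C)C)=C(C)[C@@H]2CC[C@@]1(C)O[Si](CC)(CC)CC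
A1 | alternative 1 | methyl (2E,6S,8E,10E)-6-acetoxy-11-(tert-butyldimethylsilyloxy)-3,7,7-trimethylundeca-2,8,10-trienoate | COC(=O)/C=C(\C)CC[C@H](OC(C)=O)C(C)(C)/C=C/C=C/O[Si](C)(C)C(C)(C)C
A2 | alternative 1 | methyl 3β-acetoxy-8β-(tert-butyldimethylsilyloxy)-4,4,10β-trimethyl-5α-decal-6-ene-9β-carboxylate (labdane numbering) | COC(=O)[C@@H]1[C@@]2(C)CC[C@H](OC(C)=O)C(C)(C)[C@@H]2C=C[C@@H]1O[Si](C)(C)C(C)(C)C
A3 | alternative 2 | (5R)-5-(tert-butyldimethylsilyloxy)-2,4,4-trimethylcyclohex-2-en-1-one | CC1=CC(C)(C)[C@H](O[Si](C)(C)C(C)(C)C)CC1=O
A4 | alternative 2 | tert-butyl 2-[6-(but-3-enyl)-4-(tert-butyldimethylsilyloxy)-1,5,5-trimethyl-2-oxocyclohexyl]acetate (C5 and C10 as in the target, C3 epimeric) | CC(C)(C)OC(=O)C[C@@]1(C)C(=O)C[C@@H](O[Si](C)(C)C(C)(C)C)C(C)(C)[C@@H]1CCC=C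
A5 | alternative 3 | methyl (2E)-3-[4-(tert-butyldimethylsilyloxy)-1,3,3-trimethyl-2-(3-oxobutyl)cyclohexyl]prop-2-enoate (C3, C5, C10 as in the target) | COC(=O)/C=C/[C@@]1(C)CC[C@H](O[Si](C)(C)C(C)(C)C)C(C)(C)[C@@H]1CCC(C)=O
A6 | alternative 3 | methyl 3β-(tert-butyldimethylsilyloxy)-8α-hydroxy-11-homodriman-12-oate | COC(=O)C[C@@H]1[C@@]2(C)CC[C@H](O[Si](C)(C)C(C)(C)C)C(C)(C)[C@@H]2CC[C@@]1(C)O
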